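## Retrosynthetic overview

1. The target is numbered as an 8-oxabicyclo[5.2.1]decane-6,9,10-trione: eight-membered carbocycle C1–C2–C3–C4–C5–C6–C7–C10, five-membered keto-lactone ring C1–C9(=O)–O8–C7–C10(=O). The hydroperoxide is made last, by perhydrolysis of the tertiary allylic alcohol, which is carried as its TES ether.
2. Key disconnection: C1–C10 and C5–C6. The enabling feature is C7, a carbinol carbon that carries both ketone carbons C6 and C10 and whose oxygen O8 is acylated by C9 — a hidden 2-acyloxymalonyl unit. Each of its acyl carbons faces an enolisable carbon (C1, α to C9; C5, α to the isobutyryl C=O). An open-chain diphenyl 2-acyloxy-2-prenylmalonate should therefore close both rings in one double Dieckmann/Claisen acylation: the five-membered keto-lactone first, the eight-membered ring second.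
3. The open-chain precursor comes from a keto acid (C9 acid; C1 left stereorandom because the key step re-sets it) by carboxylate displacement on diphenyl bromomalonate and C-prenylation at C7.
4. Keto acid: the C1–C2 bond is made by alkylating a 5-methylhex-4-enoate enolate with the C2 triflate; the isobutyl ketone at C5 comes from a vinyl group (9-BBN, oxidation, i-PrMgCl, oxidation).
5. The C3/C4 pair (tertiary next to quaternary) and the absolute configuration come from an enantioselective boron-enolate Ireland–Claisen rearrangement of an (E,E)-dienyl ester built from geranyl acetate (epoxide, selenide opening, selenoxide elimination).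

Key step: step 16

Assumption: in step 6 the (R,R)-configured diazaborolidine is taken to favour the chair that leads to (2R,3S)-11; if the sense of induction is the opposite, the (S,S)-reagent is used and nothing else changes.

Conventions: prenyl = 3-methylbut-2-en-1-yl; locants C1–C10 in the Why lines are the target locants defined in line 1 of the overview.

## Route

Step 1
Reactants: 1 geranyl acetate
Product: 2 (2E)-5-(3,3-dimethyloxiran-2-yl)-3-methylpent-2-en-1-yl acetate (6,7-epoxygeranyl acetate; racemic at the oxirane carbon)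
Conditions: mCPBA (1.05 equiv), NaHCO3, CH2Cl2, 0 °C
Reagents that add atoms: mCPBA, O=C(OO)c1cccc(Cl)c1
Why: Prilezhaev epoxidation is expected at the distal trisubstituted alkene, the 2,3-alkene being deactivated by the allylic acetate; the epoxide stereocentre is formed racemic and is destroyed in step 3.

Step 2
Reactants: 2 6,7-epoxygeranyl acetate
Product: 3 (2E)-5-(3,3-dimethyloxiran-2-yl)-3-methylpent-2-en-1-ol (6,7-epoxygeraniol; racemic)
Conditions: K2CO3 (cat.), MeOH, rt
Reagents that add atoms: none
Why: Base-catalysed transesterification (methanolysis) removes the acetate without opening the epoxide, so that no allylic leaving group is present when the selenolate is used.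

Step 3
Reactants: 3 6,7-epoxygeraniol
Product: 6 (2E,5E)-3,7-dimethylocta-2,5-diene-1,7-diol, via hydroxy selenide 4 (not isolated), via selenoxide 5 (not isolated)
Conditions: (PhSe)2, NaBH4, EtOH, rt → reflux; then THF, pyridine, 30% H2O2, 0 °C → rt
Reagents that add atoms: none
Why: Epoxide-to-allylic-alcohol transposition by selenolate opening at the less substituted epoxide carbon followed by selenoxide syn-elimination, which can only proceed away from the fully substituted carbinol carbon and gives the (E)-alkene; pyridine buffering limits epoxidation of the remaining alkene by perseleninic acid.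

Step 4
Reactants: 6 (2E,5E)-3,7-dimethylocta-2,5-diene-1,7-diol; 7 5-methylhex-4-enoic acid
Product: 8 (2E,5E)-7-hydroxy-3,7-dimethylocta-2,5-dien-1-yl 5-methylhex-4-enoate
Conditions: DCC, DMAP (cat.), CH2Cl2, 0 °C → rt
Reagents that add atoms: none
Why: Steglich esterification acylates the primary allylic hydroxyl selectively, the tertiary allylic hydroxyl being too hindered.

Step 5
Reactants: 8 hydroxy ester
Product: 9 (2E,5E)-3,7-dimethyl-7-[(triethylsilyl)oxy]octa-2,5-dien-1-yl 5-methylhex-4-enoate
Conditions: TESOTf, 2,6-lutidine, CH2Cl2, −78 °C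
Reagents that add atoms: triethylsilyl triflate, CC[Si](CC)(CC)OS(=O)(=O)C(F)(F)F
Why: Silylation of the tertiary alcohol with the silyl triflate gives a TES ether that should survive the boron enolate, hydride, organometallic and amide-base steps and is removed by fluoride in step 17.

Step 6
Reactants: 9 TES-protected dienyl ester
Product: 11 (2R,3S,5E)-3-ethenyl-3,7-dimethyl-2-(3-methylbut-2-en-1-yl)-7-[(triethylsilyl)oxy]oct-5-enoic acid, via boron ketene acetal 10 (not isolated)
Conditions: (R,R)-2-bromo-1,3-bis{[3,5-bis(trifluoromethyl)phenyl]sulfonyl}-4,5-diphenyl-1,3,2-diazaborolidine, i-Pr2NEt, CH2Cl2, −78 °C; then 4 °C; aqueous work-up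
Reagents that add atoms: none
Why: Enantioselective Ireland–Claisen rearrangement through a chiral boron ketene acetal: amine-mediated soft enolisation gives the enolate with the alkyl substituent cis to O–B, the chair transition state places that substituent and the long chain of the (E)-trisubstituted alkene equatorial and the methyl group axial, which sets the relative configuration of the tertiary/quaternary pair (C3/C4), and the C2-symmetric sulfonamide ligand on boron selects one enantiomeric chair, which sets the absolute configuration.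

Step 7
Reactants: 11 Claisen acid
Product: 12 (2R,3S,5E)-3-ethenyl-3,7-dimethyl-2-(3-methylbut-2-en-1-yl)-7-[(triethylsilyl)oxy]oct-5-en-1-ol
Conditions: LiAlH4, Et2O, 0 °C → rt
Reagents that add atoms: none
Why: Hydride reduction of the carboxylic acid (as its lithium carboxylate, which does not epimerise) to the primary alcohol leaves the alkenes and the silyl ether untouched.

Step 8
Reactants: 12 primary alcohol; 13 methyl 5-methylhex-4-enoate
Product: 16 methyl (4S,5S,7E)-5-ethenyl-5,9-dimethyl-2,4-bis(3-methylbut-2-en-1-yl)-9-[(triethylsilyl)oxy]dec-7-enoate (both C2 epimers), via triflate 14 (not isolated), via lithium ester enolate 15 (not isolated)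
Conditions: Tf2O, 2,6-lutidine, CH2Cl2, −78 °C; then added to 15 (from 13, LDA, THF–DMPU, −78 °C), −78 → −30 °C
Reagents that add atoms: none
Why: Ester enolate alkylation (SN2) in which the triflate is chosen as leaving group because the electrophilic CH2 is β-branched next to a quaternary carbon; the new stereocentre α to the ester (C1) is formed without control and needs none, since step 16 passes through its enolate.

Step 9
Reactants: 16 vinyl methyl ester
Product: 18 methyl (4S,5S,7E)-5-(2-hydroxyethyl)-5,9-dimethyl-2,4-bis(3-methylbut-2-en-1-yl)-9-[(triethylsilyl)oxy]dec-7-enoate (both C2 epimers), via B-alkyl-9-BBN adduct 17 (not isolated)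
Conditions: 9-BBN, THF, 0 °C → rt; then aq. NaOAc, 30% H2O2, 0 °C
Reagents that add atoms: hydrogen peroxide, OO
Why: Hydroboration–oxidation with 9-BBN is anti-Markovnikov and selective for the monosubstituted vinyl group over the trisubstituted prenyl alkenes and the hindered trans-disubstituted alkene.

Step 10
Reactants: 18 primary alcohol
Product: 19 methyl (4S,5S,7E)-5,9-dimethyl-2,4-bis(3-methylbut-2-en-1-yl)-5-(2-oxoethyl)-9-[(triethylsilyl)oxy]dec-7-enoate (both C2 epimers)
Conditions: Dess–Martin periodinane, NaHCO3, CH2Cl2, 0 °C → rt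
Reagents that add atoms: none
Why: Dess–Martin oxidation under buffered conditions gives the aldehyde, which has no stereocentre α to the carbonyl (the α-CH2 is attached to the quaternary carbon).

Step 11
Reactants: 19 aldehyde
Product: 20 methyl (4S,5S,7E)-5-(2-hydroxy-3-methylbutyl)-5,9-dimethyl-2,4-bis(3-methylbut-2-en-1-yl)-9-[(triethylsilyl)oxy]dec-7-enoate (epimers at C2 and at the carbinol carbon)
Conditions: i-PrMgCl, THF, −78 °C
Reagents that add atoms: isopropylmagnesium chloride, CC(C)[Mg]Cl
Why: Grignard addition to the aldehyde at −78 °C is faster than attack on the α-branched methyl ester; the carbinol configuration is irrelevant because it is oxidised in step 12.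

Step 12
Reactants: 20 secondary alcohol
Product: 21 methyl (4S,5S,7E)-5,9-dimethyl-2,4-bis(3-methylbut-2-en-1-yl)-5-(3-methyl-2-oxobutyl)-9-[(triethylsilyl)oxy]dec-7-enoate (both C2 epimers)
Conditions: Dess–Martin periodinane, NaHCO3, CH2Cl2, rt
Reagents that add atoms: none
Why: Dess–Martin oxidation of the secondary alcohol gives the isobutyl ketone without touching the alkenes or the silyl ether.

Step 13
Reactants: 21 keto ester
Product: 22 (4S,5S,7E)-5,9-dimethyl-2,4-bis(3-methylbut-2-en-1-yl)-5-(3-methyl-2-oxobutyl)-9-[(triethylsilyl)oxy]dec-7-enoic acid (both C2 epimers)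
Conditions: LiOH·H2O, THF/MeOH/H2O, 45 °C; then aq. HCl to pH 4, 0 °C
Reagents that add atoms: lithium hydroxide, [Li+].[OH-]
Why: Saponification (BAc2) of the hindered methyl ester; the tertiary TES ether and the ketone tolerate hydroxide and a brief pH 4 work-up, and epimerisation α to the carboxylate is without consequence.

Step 14
Reactants: 23 diphenyl malonate
Product: 24 diphenyl 2-bromomalonate
Conditions: Br2 (1.0 equiv), CH2Cl2, 0 °C → rt
Reagents that add atoms: bromine, BrBr
Why: α-Bromination of the malonate through its enol (the standard route to bromomalonic esters), kept at mono-bromination by stoichiometry; the O-acylated phenyl rings are not attacked by bromine without a Lewis acid.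

Step 15
Reactants: 22 keto acid; 24 diphenyl 2-bromomalonate
Product: 26 diphenyl 2-{[(4S,5S,7E)-5,9-dimethyl-2,4-bis(3-methylbut-2-en-1-yl)-5-(3-methyl-2-oxobutyl)-9-[(triethylsilyl)oxy]dec-7-enoyl]oxy}-2-(3-methylbut-2-en-1-yl)propanedioate (both epimers at the acyl α-carbon), via acyloxymalonate 25 (not isolated)
Conditions: Cs2CO3 (0.5 equiv), DMF, 0 °C, then 24; then K2CO3, prenyl bromide, rt
Reagents that add atoms: prenyl bromide, CC(C)=CCBr
Why: Carboxylate SN2 displacement on the α-bromomalonate gives the acyloxymalonate, whose remaining C–H (the only carbonate-acidic site) is then C-alkylated by prenyl bromide at its primary terminus (SN2 of a soft stabilised carbanion); the new quaternary carbon (C7) bears two identical ester groups and is therefore not yet a stereocentre.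

Step 16
Reactants: 26 diphenyl 2-acyloxy-2-prenylmalonate
Product: 29 (1R,3S,4R,5R,7S)-4-methyl-1,3,7-tris(3-methylbut-2-en-1-yl)-4-{(2E)-4-methyl-4-[(triethylsilyl)oxy]pent-2-en-1-yl}-5-(2-methylpropanoyl)-8-oxabicyclo[5.2.1]decane-6,9,10-trione, via dilithium dienolate 27 (not isolated), via monocyclic keto-lactone enolate 28 (not isolated)
Conditions: LDA (3.3 equiv), THF, −78 °C (26 added slowly, final 0.005 M) → 0 °C; AcOH quench
Reagents that add atoms: none
Why: Slow addition of 26 to excess LDA should give the dilithium species 27 enolised at C1 (α to the C9 ester) and at the C5 methylene of the ketone, so that C9 is an enolate carbon and is protected from the ketone enolate; the ester enolate then attacks one of the two phenyl esters on C7 in a 5-exo-trig Dieckmann acylation (C1–C10, five-membered keto-lactone 28, phenoxide expelled), and the C5 enolate attacks the remaining phenyl ester in an 8-exo-trig Claisen acylation (C5–C6, eight-membered ring), after which the third equivalent of base stores the product as its 1,3-diketonate and makes the sequence irreversible. The closest known reaction types are the Lacey–Dieckmann cyclisation of α-acyloxy esters to furan-2,4-diones and the high-dilution Dieckmann/Claisen closure of eight-membered rings, here with aryl esters as acyl donors whose leaving group cannot reopen the products. C7 is prochiral in 26, so C7 and C1 become stereocentres together in the first closure: the C2 chain on C1 and the residual ester on C7 are expected cis because the bulky chain avoids the C7 prenyl group across the forming ring, and only this cis isomer can undergo the second closure, which therefore acts as a filter. The absolute sense at C1/C7 relative to C3/C4 rests on 1,3-induction from C3 in the chelated dienolate (C3–C4 bond anti to the enolate, C3 prenyl group shielding one face) and is the least secure element; the C1,C7-diastereomer would be separable at 29. C5 is set last, under thermodynamic control, when the diketonate is protonated, and should adopt the configuration that this epimerisable centre holds in the natural product. The step needs enolisation of the ketone at CH2 and not at the isopropyl methine (kinetic preference, and only the methylene enolate has a productive ring closure) and acylation of the C5 enolate at C6 rather than at the lactone carbonyl C9 or the hindered ketone C10 (C6 is an aryl ester on an oxygen-bearing quaternary carbon and the strongest acyl donor present).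

Step 17
Reactants: 29 bicyclic TES ether
Product: 30 (1R,3S,4R,5R,7S)-4-[(2E)-4-hydroxy-4-methylpent-2-en-1-yl]-4-methyl-1,3,7-tris(3-methylbut-2-en-1-yl)-5-(2-methylpropanoyl)-8-oxabicyclo[5.2.1]decane-6,9,10-trione
Conditions: HF·pyridine, pyridine, THF, 0 °C
Reagents that add atoms: none
Why: Fluoride-driven cleavage of the tertiary silyl ether (Si–F bond formation) under buffered HF·pyridine, conditions too weakly basic and nucleophilic to open the keto-lactone or cause retro-Claisen cleavage.

Step 18
Reactants: 30 tertiary allylic alcohol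
Product: 31 (1R,3S,4R,5R,7S)-4-[(2E)-4-hydroperoxy-4-methylpent-2-en-1-yl]-4-methyl-1,3,7-tris(3-methylbut-2-en-1-yl)-5-(2-methylpropanoyl)-8-oxabicyclo[5.2.1]decane-6,9,10-trione (CNP0545483.1)
Conditions: 50% aq. H2O2 (excess), p-TsOH·H2O (cat.), THF, 0 °C
Reagents that add atoms: hydrogen peroxide, OO
Why: Acid-catalysed perhydrolysis (SN1) of the tertiary allylic alcohol: ionisation gives the 1,1-dimethylallyl-type cation, which hydrogen peroxide should capture under kinetic control at its tertiary terminus, as in the solvolysis of prenyl derivatives, with the (E)-geometry of the allyl cation retained.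

## Compound list

1 | geranyl acetate | CC(=O)OC/C=C(\C)CCC=C(C)C | starting material
2 | 6,7-epoxygeranyl acetate (racemic) | CC(=O)OC/C=C(\C)CCC1OC1(C)C | intermediate
3 | 6,7-epoxygeraniol (racemic) | OC/C=C(\C)CCC1OC1(C)C | intermediate
4 | (2E)-3,7-dimethyl-6-(phenylselanyl)oct-2-ene-1,7-diol (hydroxy selenide, racemic) | OC/C=C(\C)CCC([Se]c1ccccc1)C(C)(C)O | intermediate
5 | (2E)-3,7-dimethyl-6-(phenylseleninyl)oct-2-ene-1,7-diol (selenoxide) | OC/C=C(\C)CCC([Se](=O)c1ccccc1)C(C)(C)O | intermediate
6 | (2E,5E)-3,7-dimethylocta-2,5-diene-1,7-diol | OC/C=C(\C)C/C=C/C(C)(C)O | intermediate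
7 | 5-methylhex-4-enoic acid | CC(C)=CCCC(=O)O | starting material
8 | (2E,5E)-7-hydroxy-3,7-dimethylocta-2,5-dien-1-yl 5-methylhex-4-enoate | CC(C)=CCCC(=O)OC/C=C(\C)C/C=C/C(C)(C)O | intermediate
9 | (2E,5E)-3,7-dimethyl-7-[(triethylsilyl)oxy]octa-2,5-dien-1-yl 5-methylhex-4-enoate | CC(C)=CCCC(=O)OC/C=C(\C)C/C=C/C(C)(C)O[Si](CC)(CC)CC | intermediate
10 | boron ketene acetal of 9 (prenyl-bearing CH2 cis to O–B; boron in the (R,R)-1,3-bis(arylsulfonyl)-4,5-diphenyl-1,3,2-diazaborolidine) | CC(C)=CC/C=C(\OB1N(S(=O)(=O)c2cc(cc(c2)C(F)(F)F)C(F)(F)F)[C@H](c2ccccc2)[C@@H](c2ccccc2)N1S(=O)(=O)c1cc(cc(c1)C(F)(F)F)C(F)(F)F)OC/C=C(\C)C/C=C/C(C)(C)O[Si](CC)(CC)CC | intermediate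
11 | (2R,3S,5E)-3-ethenyl-3,7-dimethyl-2-(3-methylbut-2-en-1-yl)-7-[(triethylsilyl)oxy]oct-5-enoic acid | CC(C)=CC[C@@H](C(=O)O)[C@@](C=C)(C)C/C=C/C(C)(C)O[Si](CC)(CC)CC | intermediate
12 | (2R,3S,5E)-3-ethenyl-3,7-dimethyl-2-(3-methylbut-2-en-1-yl)-7-[(triethylsilyl)oxy]oct-5-en-1-ol | CC(C)=CC[C@@H](CO)[C@@](C=C)(C)C/C=C/C(C)(C)O[Si](CC)(CC)CC | intermediate
13 | methyl 5-methylhex-4-enoate | COC(=O)CCC=C(C)C | starting material
14 | trifluoromethanesulfonate of 12 | CC(C)=CC[C@@H](COS(=O)(=O)C(F)(F)F)[C@@](C=C)(C)C/C=C/C(C)(C)O[Si](CC)(CC)CC | intermediate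
15 | lithium enolate of 13 | COC([O-])=CCC=C(C)C.[Li+] | intermediate
16 | methyl (4S,5S,7E)-5-ethenyl-5,9-dimethyl-2,4-bis(3-methylbut-2-en-1-yl)-9-[(triethylsilyl)oxy]dec-7-enoate (C2 epimers) | CC(C)=CC[C@@H](CC(CC=C(C)C)C(=O)OC)[C@@](C=C)(C)C/C=C/C(C)(C)O[Si](CC)(CC)CC | intermediate
17 | B-alkyl-9-borabicyclo[3.3.1]nonane adduct of 16 (boron on the terminal vinyl carbon) | CC(C)=CC[C@@H](CC(CC=C(C)C)C(=O)OC)[C@@](CCB1C2CCCC1CCC2)(C)C/C=C/C(C)(C)O[Si](CC)(CC)CC | intermediate
18 | methyl (4S,5S,7E)-5-(2-hydroxyethyl)-5,9-dimethyl-2,4-bis(3-methylbut-2-en-1-yl)-9-[(triethylsilyl)oxy]dec-7-enoate (C2 epimers) | CC(C)=CC[C@@H](CC(CC=C(C)C)C(=O)OC)[C@@](CCO)(C)C/C=C/C(C)(C)O[Si](CC)(CC)CC | intermediate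
19 | methyl (4S,5S,7E)-5,9-dimethyl-2,4-bis(3-methylbut-2-en-1-yl)-5-(2-oxoethyl)-9-[(triethylsilyl)oxy]dec-7-enoate (C2 epimers) | CC(C)=CC[C@@H](CC(CC=C(C)C)C(=O)OC)[C@@](CC=O)(C)C/C=C/C(C)(C)O[Si](CC)(CC)CC | intermediate
20 | methyl (4S,5S,7E)-5-(2-hydroxy-3-methylbutyl)-5,9-dimethyl-2,4-bis(3-methylbut-2-en-1-yl)-9-[(triethylsilyl)oxy]dec-7-enoate (epimers at C2 and at the carbinol carbon) | CC(C)=CC[C@@H](CC(CC=C(C)C)C(=O)OC)[C@@](CC(O)C(C)C)(C)C/C=C/C(C)(C)O[Si](CC)(CC)CC | intermediate
21 | methyl (4S,5S,7E)-5,9-dimethyl-2,4-bis(3-methylbut-2-en-1-yl)-5-(3-methyl-2-oxobutyl)-9-[(triethylsilyl)oxy]dec-7-enoate (C2 epimers) | CC(C)=CC[C@@H](CC(CC=C(C)C)C(=O)OC)[C@@](CC(=O)C(C)C)(C)C/C=C/C(C)(C)O[Si](CC)(CC)CC | intermediate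
22 | (4S,5S,7E)-5,9-dimethyl-2,4-bis(3-methylbut-2-en-1-yl)-5-(3-methyl-2-oxobutyl)-9-[(triethylsilyl)oxy]dec-7-enoic acid (C2 epimers) | CC(C)=CC[C@@H](CC(CC=C(C)C)C(=O)O)[C@@](CC(=O)C(C)C)(C)C/C=C/C(C)(C)O[Si](CC)(CC)CC | intermediate
23 | diphenyl malonate | O=C(CC(=O)Oc1ccccc1)Oc1ccccc1 | starting material
24 | diphenyl 2-bromomalonate | O=C(Oc1ccccc1)C(Br)C(=O)Oc1ccccc1 | intermediate
25 | diphenyl 2-(acyloxy)malonate from 22 and 24 (acyl = the decenoyl group of 22) | CC(C)=CC[C@@H](CC(CC=C(C)C)C(=O)OC(C(=O)Oc1ccccc1)C(=O)Oc1ccccc1)[C@@](CC(=O)C(C)C)(C)C/C=C/C(C)(C)O[Si](CC)(CC)CC | intermediate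
26 | diphenyl 2-(acyloxy)-2-(3-methylbut-2-en-1-yl)malonate (acyl = the decenoyl group of 22; epimers at the acyl α-carbon) | CC(C)=CC[C@@H](CC(CC=C(C)C)C(=O)OC(CC=C(C)C)(C(=O)Oc1ccccc1)C(=O)Oc1ccccc1)[C@@](CC(=O)C(C)C)(C)C/C=C/C(C)(C)O[Si](CC)(CC)CC | intermediate
27 | dilithium dienolate of 26 (ester α-carbon and ketone methylene) | CC(C)=CC[C@@H](CC(CC=C(C)C)=C([O-])OC(CC=C(C)C)(C(=O)Oc1ccccc1)C(=O)Oc1ccccc1)[C@@](C=C([O-])C(C)C)(C)C/C=C/C(C)(C)O[Si](CC)(CC)CC.[Li+].[Li+] | intermediate
28 | lithium ketone enolate of the monocyclic 3,5-dioxooxolane-2-carboxylic acid phenyl ester (C1–C10 bond formed; C1 R, C7 R) | CC(C)=CC[C@@H](C[C@@]1(CC=C(C)C)C(=O)O[C@@](CC=C(C)C)(C(=O)Oc2ccccc2)C1=O)[C@@](C=C([O-])C(C)C)(C)C/C=C/C(C)(C)O[Si](CC)(CC)CC.[Li+] | intermediate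
29 | (1R,3S,4R,5R,7S)-4-methyl-1,3,7-tris(3-methylbut-2-en-1-yl)-4-{(2E)-4-methyl-4-[(triethylsilyl)oxy]pent-2-en-1-yl}-5-(2-methylpropanoyl)-8-oxabicyclo[5.2.1]decane-6,9,10-trione | CC(C)=CC[C@H]1C[C@@]2(CC=C(C)C)C(=O)O[C@@](CC=C(C)C)(C(=O)[C@@H](C(=O)C(C)C)[C@]1(C)C/C=C/C(C)(C)O[Si](CC)(CC)CC)C2=O | intermediate
30 | (1R,3S,4R,5R,7S)-4-[(2E)-4-hydroxy-4-methylpent-2-en-1-yl]-4-methyl-1,3,7-tris(3-methylbut-2-en-1-yl)-5-(2-methylpropanoyl)-8-oxabicyclo[5.2.1]decane-6,9,10-trione | CC(C)=CC[C@H]1C[C@@]2(CC=C(C)C)C(=O)O[C@@](CC=C(C)C)(C(=O)[C@@H](C(=O)C(C)C)[C@]1(C)C/C=C/C(C)(C)O)C2=O | intermediate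
31 | (1R,3S,4R,5R,7S)-4-[(2E)-4-hydroperoxy-4-methylpent-2-en-1-yl]-4-methyl-1,3,7-tris(3-methylbut-2-en-1-yl)-5-(2-methylpropanoyl)-8-oxabicyclo[5.2.1]decane-6,9,10-trione (CNP0545483.1) | CC(C)=CC[C@H]1C[C@@]2(CC=C(C)C)C(=O)O[C@@](CC=C(C)C)(C(=O)[C@@H](C(=O)C(C)C)[C@]1(C)C/C=C/C(C)(C)OO)C2=O | target

## Summary and risks

Total step count: 18 (17 in the main line plus step 14, the preparation of 24).
Longest linear sequence: 17 steps (geranyl acetate 1 to 31: steps 1–13 and 15–18).

Steps most likely to fail:

Step 16. The ketone enolate may close a six-membered ring onto the C9 carbonyl (before or after the first cyclisation) faster than the eight-membered ring onto C6, and the first closure may show low facial selectivity at C1; both reflect too small a reactivity gap between the phenyl esters and the C9 ester. The fallback widens that gap by changing the acyl donors to acyl fluorides. It sets out from keto acid 22, which is O-alkylated (caesium carboxylate, DMF) with diallyl 2-bromomalonate F1 (from diallyl malonate, NaH, then NBS) to the diallyl acyloxymalonate F2 and C-prenylated (K2CO3, prenyl bromide) to the diallyl 2-acyloxy-2-prenylmalonate F3. Pd(PPh3)4 and morpholine then remove both allyl groups to give the malonic diacid F4, and cyanuric fluoride with pyridine in CH2Cl2 converts it into the bis(acyl fluoride) F5. Treatment of F5 with LDA under the conditions of step 16 should give 29, where the route is rejoined; a C1,C7-diastereomer would be removed by chromatography at that stage.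

Step 18. Ionisation under Brønsted acid may be followed by capture at the secondary allyl terminus, by elimination to the 1,3-diene, or by acid-induced addition of the enolised diketone to a prenyl alkene. The fallback replaces protic activation by silver-assisted perhydrolysis of an allylic halide. It sets out from alcohol 30, which is converted with PBr3 and a trace of pyridine in Et2O at −30 °C into the allylically transposed secondary allylic bromide F6. Silver trifluoroacetate and ethereal H2O2 at 0 °C then ionise the bromide under essentially neutral conditions, and capture of the allyl cation at its tertiary terminus should give 31 directly.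

Step 6. Soft enolisation by the boron reagent may be incomplete, the enolate geometry may leak, or the controller may discriminate poorly between the two chairs with the trisubstituted allyl terminus, any of which erodes diastereo- or enantioselectivity. The fallback separates the relative from the absolute control. It sets out from ester 9, which is rearranged under achiral Ireland–Claisen conditions (LDA, THF–DMPU, TBSCl, −78 °C → rt, then hydrolysis of the silyl ester) to racemic acid, i.e. 11 together with its enantiomer, the (2S,3R)-acid F7. The mixed pivalic anhydride (PivCl, Et3N) is coupled with lithiated (S)-4-benzyloxazolidin-2-one to give the N-acyloxazolidinone F8 of the (2R,3S)-acid and the diastereomeric N-acyloxazolidinone F9 of the (2S,3R)-acid, which are separated by chromatography. Reduction of F8 with LiBH4 gives alcohol 12, where the route is rejoined.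

Further compounds

F1 | step 16 | diallyl 2-bromomalonate | C=CCOC(=O)C(Br)C(=O)OCC=C
F2 | step 16 | diallyl 2-(acyloxy)malonate (acyl = the decenoyl group of 22) | CC(C)=CC[C@@H](CC(CC=C(C)C)C(=O)OC(C(=O)OCC=C)C(=O)OCC=C)[C@@](CC(=O)C(C)C)(C)C/C=C/C(C)(C)O[Si](CC)(CC)CC
F3 | step 16 | diallyl 2-(acyloxy)-2-(3-methylbut-2-en-1-yl)malonate | CC(C)=CC[C@@H](CC(CC=C(C)C)C(=O)OC(CC=C(C)C)(C(=O)OCC=C)C(=O)OCC=C)[C@@](CC(=O)C(C)C)(C)C/C=C/C(C)(C)O[Si](CC)(CC)CC
F4 | step 16 | 2-(acyloxy)-2-(3-methylbut-2-en-1-yl)malonic acid | CC(C)=CC[C@@H](CC(CC=C(C)C)C(=O)OC(CC=C(C)C)(C(=O)O)C(=O)O)[C@@](CC(=O)C(C)C)(C)C/C=C/C(C)(C)O[Si](CC)(CC)CC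
F5 | step 16 | 2-(acyloxy)-2-(3-methylbut-2-en-1-yl)malonyl difluoride | CC(C)=CC[C@@H](CC(CC=C(C)C)C(=O)OC(CC=C(C)C)(C(=O)F)C(=O)F)[C@@](CC(=O)C(C)C)(C)C/C=C/C(C)(C)O[Si](CC)(CC)CC
F6 | step 18 | secondary allylic bromide of 30 (side chain CH2–CHBr–CH=C(CH3)2, both epimers at CHBr) | CC(C)=CC[C@H]1C[C@@]2(CC=C(C)C)C(=O)O[C@@](CC=C(C)C)(C(=O)[C@@H](C(=O)C(C)C)[C@]1(C)CC(Br)C=C(C)C)C2=O
F7 | step 6 | (2S,3R,5E)-3-ethenyl-3,7-dimethyl-2-(3-methylbut-2-en-1-yl)-7-[(triethylsilyl)oxy]oct-5-enoic acid (enantiomer of 11) | CC(C)=CC[C@H](C(=O)O)[C@](C=C)(C)C/C=C/C(C)(C)O[Si](CC)(CC)CC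
F8 | step 6 | (S)-4-benzyl-3-[(2R,3S)-acyl]oxazolidin-2-one of 11 | CC(C)=CC[C@@H](C(=O)N1[C@@H](Cc2ccccc2)COC1=O)[C@@](C=C)(C)C/C=C/C(C)(C)O[Si](CC)(CC)CC
F9 | step 6 | (S)-4-benzyl-3-[(2S,3R)-acyl]oxazolidin-2-one of F7 | CC(C)=CC[C@H](C(=O)N1[C@@H](Cc2ccccc2)COC1=O)[C@](C=C)(C)C/C=C/C(C)(C)O[Si](CC)(CC)CC
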